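**Plan**
- The retrosynthesis cuts two ring bonds of the phenol, C1–C2 and C3–C4 (C1 carries the acyloxyethyl arm, C4 the hydroxyl), and the ester C(=O)–O bond.
- What makes this possible: the C4 oxygen and the C1 arm are para, which is the relationship the ring oxygen of a 2-substituted furan has across its C5 and C2. The furan therefore supplies C1, C6, C5, C4 and the oxygen, and a two-carbon acetylene equivalent supplies C2 and C3.
- Forward: alcohol 1 is acylated with acid chloride 2 to give furan ester 3. Cycloaddition of 3 with disulfone 4 closes the six-membered carbocycle as the oxygen-bridged adduct 5.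
- Reductive removal of both sulfonyl groups gives diene 6, and acid opens the oxygen bridge at C1 and aromatises the ring to the target 7.
- Stereochemistry: the target has no stereocentre. The four stereocentres formed in the cycloaddition are transient and are all erased by desulfonylation and aromatisation, so no stereocontrol is needed.

Key step: step 2

Remark: atom labels C1–C6 in the text are those of the benzene ring of the target, while the systematic names of the bicyclic intermediates use their own locants; adduct 5 is assumed to be carried on as the mixture of its two racemic trans diastereomers, since both converge on the achiral diene 6.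

Step 1
Reactants: 1 2-(furan-2-yl)ethanol; 2 docosanoyl chloride
Product: 3 2-(furan-2-yl)ethyl docosanoate
Conditions: pyridine (1.5 equiv), DMAP (cat.), CH2Cl2, 0 °C → rt
Reagents that add atoms: none
Why: DMAP-catalysed acylation of a primary alcohol by an acid chloride (nucleophilic acyl substitution) is fast, and the pyridine scavenges HCl so that the acid-sensitive furan is not exposed to it; no stereocentre is formed.

Step 2
Reactants: 3 2-(furan-2-yl)ethyl docosanoate; 4 (E)-1,2-bis(phenylsulfonyl)ethene
Product: 5 2-[trans-5,6-bis(phenylsulfonyl)-7-oxabicyclo[2.2.1]hept-2-en-1-yl]ethyl docosanoate (racemic; mixture of the 5-exo,6-endo and 5-endo,6-exo diastereomers)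
Conditions: 4 (1.1 equiv), CH2Cl2 (ca. 1 M), rt → 40 °C, sealed tube, dark
Reagents that add atoms: none
Why: This is a Diels–Alder reaction in which the 2-alkylfuran (raised HOMO) and the doubly sulfonyl-activated alkene (low LUMO) combine in a concerted, suprafacial, normal-electron-demand [4+2] cycloaddition that forms the C1–C2 and C3–C4 bonds together. The closest known reaction type is the cycloaddition of furans with 1,2-bis(phenylsulfonyl)ethene used as an acetylene equivalent. The six-membered carbocycle C1–C6 closes by intermolecular [4+2] cycloaddition, and the furan oxygen is left as the one-atom bridge between C1 and C4. Of the four new stereocentres, the two bridgeheads are locked cis by the oxygen bridge and the sulfonyl-bearing carbons C2 and C3 are trans because the E geometry of 4 is transferred suprafacially; which sulfonyl group lies exo is not controlled and need not be, since every stereocentre is destroyed in steps 3 and 4. No regioselectivity is required because 4 is symmetrical, and the only demand, that cycloaddition outruns cycloreversion, should be met by the electron-rich diene, the strongly electron-poor dienophile, high concentration and mild temperature.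

Step 3
Reactants: 5 2-[trans-5,6-bis(phenylsulfonyl)-7-oxabicyclo[2.2.1]hept-2-en-1-yl]ethyl docosanoate
Product: 6 2-(7-oxabicyclo[2.2.1]hepta-2,5-dien-1-yl)ethyl docosanoate
Conditions: Na/Hg (5% Na, excess), NaH2PO4, THF/MeOH (2:1), −20 → 0 °C
Reagents that add atoms: none
Why: In this Julia-type reductive elimination of a vicinal disulfone, electron transfer from Na/Hg expels one benzenesulfinate and the resulting β-sulfonyl carbanion expels the second to form the C2=C3 alkene, while the NaH2PO4 buffer and low temperature should keep methoxide too scarce to transesterify the docosanoate; the sulfonyl-bearing stereocentres vanish and 6 is achiral.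

Step 4
Reactants: 6 2-(7-oxabicyclo[2.2.1]hepta-2,5-dien-1-yl)ethyl docosanoate
Product: 7 2-(4-hydroxyphenyl)ethyl docosanoate
Conditions: TsOH·H2O (5 mol%), CH2Cl2 (dilute), 0 °C → rt
Reagents that add atoms: none
Why: In this acid-catalysed isomerisation of a 7-oxanorbornadiene to a phenol, protonation of the bridge oxygen is followed by heterolysis of the C1–O bond, preferred over C4–O because it gives a tertiary, doubly allylic cyclohexadienyl cation, and loss of the C4 proton from this arenium ion aromatises the ring with the former furan oxygen as the para hydroxyl; the anhydrous conditions leave the ester untouched and no stereocentre remains.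

**Compound list**
1 | 2-(furan-2-yl)ethanol | OCCc1ccco1 | starting material
2 | docosanoyl chloride | CCCCCCCCCCCCCCCCCCCCCC(=O)Cl | starting material
3 | 2-(furan-2-yl)ethyl docosanoate | CCCCCCCCCCCCCCCCCCCCCC(=O)OCCc1ccco1 | intermediate
4 | (E)-1,2-bis(phenylsulfonyl)ethene | O=S(=O)(/C=C/S(=O)(=O)c1ccccc1)c1ccccc1 | starting material
5 | 2-[trans-5,6-bis(phenylsulfonyl)-7-oxabicyclo[2.2.1]hept-2-en-1-yl]ethyl docosanoate (racemic; mixture of two diastereomers; the 5-exo,6-endo isomer is drawn in relative configuration, the 5-endo,6-exo isomer accompanies it) | CCCCCCCCCCCCCCCCCCCCCC(=O)OCC[C@@]12C=C[C@@H](O1)[C@@H](S(=O)(=O)c1ccccc1)[C@@H]2S(=O)(=O)c1ccccc1 | intermediate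
6 | 2-(7-oxabicyclo[2.2.1]hepta-2,5-dien-1-yl)ethyl docosanoate (achiral) | CCCCCCCCCCCCCCCCCCCCCC(=O)OCCC12C=CC(O1)C=C2 | intermediate
7 | 2-(4-hydroxyphenyl)ethyl docosanoate | CCCCCCCCCCCCCCCCCCCCCC(=O)OCCc1ccc(O)cc1 | target

Total step count: 4
Longest linear sequence: 4 steps (1 → 3 → 5 → 6 → 7)

**Steps most likely to fail**

Step 2 (cycloaddition). The E-dienophile may add too slowly to the furan, and the adduct may revert on warming, so that conversion stalls. The fallback sets out from 3 and uses (Z)-1,2-bis(phenylsulfonyl)ethene (O=S(=O)(/C=C\S(=O)(=O)c1ccccc1)c1ccccc1), the geometric isomer generally regarded as the better dienophile toward cyclic dienes such as furans, in CH2Cl2 at rt. It should give the cis-disulfone adduct 2-[cis-5,6-bis(phenylsulfonyl)-7-oxabicyclo[2.2.1]hept-2-en-1-yl]ethyl docosanoate F1. Its two sulfonyl groups would be removed with Na/Hg and NaH2PO4 in THF/MeOH as in step 3, and the route is rejoined at 6.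

Step 3 (reductive elimination). Methoxide generated at the amalgam surface may transesterify or cleave the docosanoate faster than the buffer neutralises it. The fallback introduces the ester last and sets out from 1. Cycloaddition of 1 with 4 (CH2Cl2, rt → 40 °C) should give 2-[trans-5,6-bis(phenylsulfonyl)-7-oxabicyclo[2.2.1]hept-2-en-1-yl]ethanol F2. Na/Hg with NaH2PO4 in MeOH would then give 2-(7-oxabicyclo[2.2.1]hepta-2,5-dien-1-yl)ethanol F3, which carries no base-labile group. Catalytic TsOH in CH2Cl2 should isomerise it to 4-(2-hydroxyethyl)phenol F4. Immobilised Candida antarctica lipase B with docosanoic acid (CCCCCCCCCCCCCCCCCCCCCC(=O)O) and 4 Å molecular sieves in toluene at 60 °C would acylate only the primary aliphatic hydroxyl, which returns the route at 7.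

Step 4 (bridge opening). The cationic intermediates may alkylate the electron-rich phenol as it forms, or the diene may oligomerise under acid. The fallback sets out from 6 and opens the bridge acylatively with Ac2O and catalytic BF3·OEt2 in CH2Cl2 at −20 °C. The bridge oxygen would be acylated before the C1–O bond breaks, so the ring should aromatise to the much less nucleophilic aryl acetate 2-(4-acetoxyphenyl)ethyl docosanoate F5. Pyrrolidine in CH2Cl2 at 0 °C → rt would then remove the phenolic acetate by aminolysis without touching the alkyl ester, and the route is rejoined at 7.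

Further compounds
F1 | step 2 | 2-[cis-5,6-bis(phenylsulfonyl)-7-oxabicyclo[2.2.1]hept-2-en-1-yl]ethyl docosanoate (racemic; exo,exo isomer drawn in relative configuration, the endo,endo isomer may accompany it) | CCCCCCCCCCCCCCCCCCCCCC(=O)OCC[C@@]12C=C[C@@H](O1)[C@@H](S(=O)(=O)c1ccccc1)[C@H]2S(=O)(=O)c1ccccc1
F2 | step 3 | 2-[trans-5,6-bis(phenylsulfonyl)-7-oxabicyclo[2.2.1]hept-2-en-1-yl]ethanol (racemic; 5-exo,6-endo isomer drawn in relative configuration, the 5-endo,6-exo isomer accompanies it) | OCC[C@@]12C=C[C@@H](O1)[C@@H](S(=O)(=O)c1ccccc1)[C@@H]2S(=O)(=O)c1ccccc1
F3 | step 3 | 2-(7-oxabicyclo[2.2.1]hepta-2,5-dien-1-yl)ethanol | OCCC12C=CC(O1)C=C2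
F4 | step 3 | 4-(2-hydroxyethyl)phenol | OCCc1ccc(O)cc1
F5 | step 4 | 2-(4-acetoxyphenyl)ethyl docosanoate | CCCCCCCCCCCCCCCCCCCCCC(=O)OCCc1ccc(OC(C)=O)cc1
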